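## Retrosynthetic overview

1. The acetate and the primary bromide come last, from an acetonide-protected diol. The neopentylic ring C–Br bond comes from SN2 inversion (Appel) of a ring carbinol that lies trans to the side chain.
2. The ring CH–CH2 bond to the side chain comes from regiospecific alkylation of a ring enolate, trans to a silyloxy group, with a (Z)-allylic bromide. That bromide is made from an (S)-glycerate-derived methyl ketone by Z-selective Wittig olefination. The exocyclic methylene comes from the ring ketone.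
3. The only carbocycle is formed first, by a formal [4+2] cycloaddition of the silyl dienol ether of mesityl oxide with acrolein. This makes the ring CH2–CH2 bond and the bond from the future CHBr carbon to the C(CH3)2 carbon. The formyl activating group is then excised oxidatively and the ketone is reduced enantioselectively (CBS).
4. Enabling feature: in the cyclohexane ring, the carbon carrying the exocyclic CH2 is flanked by a ring CH2 and by the side-chain-bearing CH, which is bonded to the C(CH3)2 carbon. With the methylene carbon read as a ketone, this CH2–C(=O)–CH–C(CH3)2 array is mesityl oxide, i.e. a 2-silyloxy-4,4-dimethyl diene. The remaining CH2–CHBr pair is a two-carbon acceptor whose heteroatom-bearing carbon lies 1,4 to the oxygenated carbon and next to the quaternary carbon.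
5. Stereocontrol: the CBS reduction sets the ring carbinol, which directs the alkylation at the neighbouring ring CH and is then inverted to the bromide. The side-chain carbinol comes from the chiral pool.

Key step: step 2

Remark: the silyloxyethyl phosphonium salt and methyl (S)-glycerate acetonide are taken as catalogue compounds.

## Route

Step 1
Reactants: 1 mesityl oxide (4-methylpent-3-en-2-one)
Product: 3 tert-butyldimethyl[(4-methylpenta-1,3-dien-2-yl)oxy]silane, via lithium dienolate 2 (not isolated)
Conditions: LiN(iPr)2, THF, −78 °C; then TBSCl, DMPU, −78 °C to rt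
Reagents that add atoms: tert-butyldimethylsilyl chloride, CC(C)(C)[Si](C)(C)Cl
Why: Kinetic deprotonation of the enone at the α′-methyl group by the hindered amide base, followed by O-silylation of the cross-conjugated enolate (silyl enol ether formation), should give the 2-silyloxydiene; no stereocentre is formed.

Step 2
Reactants: 3 tert-butyldimethyl[(4-methylpenta-1,3-dien-2-yl)oxy]silane; 4 acrolein (prop-2-enal)
Product: 5 rac-4-[(tert-butyldimethylsilyl)oxy]-2,2-dimethylcyclohex-3-ene-1-carbaldehyde
Conditions: AlBr3/AlMe3 (10:1, 20 mol%), toluene/CH2Cl2, −40 to 0 °C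
Reagents that add atoms: none
Why: Formal Diels–Alder cycloaddition run as a Lewis acid-promoted Mukaiyama–Michael/Michael sequence: the CH2 terminus of the enol silane of 3 attacks the β-carbon of AlBr3-bound acrolein (first bond, ring CH2–CH2), and the aluminium enolate then closes onto the gem-dimethyl terminus of the silyloxyallyl cation (second bond, CH(CHO)–C(CH3)2), which regenerates the enol silane. The closest known reaction type is the AlBr3/AlMe3-promoted Diels–Alder reaction of 4,4-disubstituted 2-silyloxydienes with enones, which forges quaternary carbons that thermal cycloadditions of such s-cis-disfavoured dienes do not reach. The six-membered ring is closed in [4+2] fashion, its second bond by a 6-endo-trig conjugate closure. The only new stereocentre, the formyl-bearing carbon, forms as a racemate and needs no control because step 3 turns it into a carbonyl carbon. The step needs "para" regioselectivity (formyl carbon bonded to the quaternary carbon, 1,4 to the silyloxy carbon) and an enol silane that points towards the CH next to the quaternary carbon; both follow from the polarisation of the 2-silyloxydiene, whose only nucleophilic terminus is the unsubstituted CH2, and from the silyl group staying on oxygen throughout. AlMe3 scavenges adventitious HBr so that the enol silane and acrolein survive.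

Step 3
Reactants: 5 rac-4-[(tert-butyldimethylsilyl)oxy]-2,2-dimethylcyclohex-3-ene-1-carbaldehyde
Product: 6 4-[(tert-butyldimethylsilyl)oxy]-2,2-dimethylcyclohex-3-en-1-one
Conditions: Cu(OAc)2 (10 mol%), 2,2'-bipyridine, DABCO, O2 (1 atm), DMF, 40 °C
Reagents that add atoms: dioxygen, O=O
Why: Copper-catalysed aerobic oxidative deformylation of an α-branched aldehyde (enolisation, α-oxygenation by O2, fragmentation to ketone and formic acid) should excise the activating formyl carbon and leave the achiral ketone with the base-stable enol silane untouched; the stereocentre of 5 is erased.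

Step 4
Reactants: 6 4-[(tert-butyldimethylsilyl)oxy]-2,2-dimethylcyclohex-3-en-1-one
Product: 7 (1R)-4-[(tert-butyldimethylsilyl)oxy]-2,2-dimethylcyclohex-3-en-1-ol
Conditions: (S)-2-methyl-CBS-oxazaborolidine (10 mol%), catecholborane, toluene, −78 °C
Reagents that add atoms: none
Why: Corey–Bakshi–Shibata reduction, in which the oxazaborolidine–borane complex binds the ketone with the quaternary α-carbon as the large and the ring CH2 as the small substituent and delivers hydride to one face, should set the (R)-carbinol, while catecholborane at low temperature spares the enol silane.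

Step 5
Reactants: 7 (1R)-4-[(tert-butyldimethylsilyl)oxy]-2,2-dimethylcyclohex-3-en-1-ol
Product: 8 tert-butyl({(1R)-4-[(tert-butyldimethylsilyl)oxy]-2,2-dimethylcyclohex-3-en-1-yl}oxy)dimethylsilane
Conditions: TBSOTf, 2,6-lutidine, CH2Cl2, −78 to 0 °C
Reagents that add atoms: tert-butyldimethylsilyl trifluoromethanesulfonate, CC(C)(C)[Si](C)(C)OS(=O)(=O)C(F)(F)F
Why: Silylation of the hindered neopentylic alcohol with the silyl triflate (silyl ether formation) protects it for the enolate chemistry without touching the stereocentre.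

Step 6
Reactants: 9 methyl (4S)-2,2-dimethyl-1,3-dioxolane-4-carboxylate
Product: 10 (4S)-N-methoxy-N,2,2-trimethyl-1,3-dioxolane-4-carboxamide
Conditions: MeNH(OMe)·HCl, iPrMgCl, THF, −20 °C
Reagents that add atoms: N,O-dimethylhydroxylamine hydrochloride, CNOC.Cl
Why: Aminolysis of the ester by the chloromagnesium amide of N,O-dimethylhydroxylamine (Weinreb amide formation) should proceed at low temperature without epimerising the α-alkoxy stereocentre.

Step 7
Reactants: 10 (4S)-N-methoxy-N,2,2-trimethyl-1,3-dioxolane-4-carboxamide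
Product: 11 1-[(4S)-2,2-dimethyl-1,3-dioxolan-4-yl]ethan-1-one
Conditions: MeMgBr, THF, 0 °C
Reagents that add atoms: methylmagnesium bromide, C[Mg]Br
Why: Grignard addition to the Weinreb amide stops at the chelated tetrahedral adduct and gives the methyl ketone on work-up, with the chiral-pool stereocentre retained.

Step 8
Reactants: 11 1-[(4S)-2,2-dimethyl-1,3-dioxolan-4-yl]ethan-1-one; 12 {2-[(tert-butyldimethylsilyl)oxy]ethyl}triphenylphosphonium bromide
Product: 14 tert-butyl({(2Z)-3-[(4R)-2,2-dimethyl-1,3-dioxolan-4-yl]but-2-en-1-yl}oxy)dimethylsilane, via phosphonium ylide 13 (not isolated)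
Conditions: KN(SiMe3)2, THF, −78 °C; then 11, −78 °C to rt
Reagents that add atoms: none
Why: Wittig olefination of an α-alkoxy methyl ketone with a non-stabilised ylide under lithium-free conditions is Z-selective for the trisubstituted alkene (ylide substituent cis to the oxygenated carbon), so the side-chain geometry should be set here, and the low temperature protects the α-stereocentre.

Step 9
Reactants: 14 tert-butyl({(2Z)-3-[(4R)-2,2-dimethyl-1,3-dioxolan-4-yl]but-2-en-1-yl}oxy)dimethylsilane
Product: 15 (2Z)-3-[(4R)-2,2-dimethyl-1,3-dioxolan-4-yl]but-2-en-1-ol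
Conditions: Bu4NF, THF, 0 °C
Reagents that add atoms: none
Why: Fluoride-mediated cleavage of the primary allylic silyl ether (desilylation) frees the alcohol without touching the acetonide or the alkene geometry.

Step 10
Reactants: 15 (2Z)-3-[(4R)-2,2-dimethyl-1,3-dioxolan-4-yl]but-2-en-1-ol
Product: 16 (4R)-4-[(2Z)-4-bromobut-2-en-2-yl]-2,2-dimethyl-1,3-dioxolane
Conditions: CBr4, PPh3, 2,6-lutidine, CH2Cl2, −20 °C
Reagents that add atoms: carbon tetrabromide, BrC(Br)(Br)Br
Why: Appel reaction of the primary allylic alcohol under buffered conditions should give the allylic bromide by SN2 displacement with the (Z)-geometry retained.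

Step 11
Reactants: 8 tert-butyl({(1R)-4-[(tert-butyldimethylsilyl)oxy]-2,2-dimethylcyclohex-3-en-1-yl}oxy)dimethylsilane; 16 (4R)-4-[(2Z)-4-bromobut-2-en-2-yl]-2,2-dimethyl-1,3-dioxolane
Product: 18 (2S,4R)-4-[(tert-butyldimethylsilyl)oxy]-2-{(2Z)-3-[(4R)-2,2-dimethyl-1,3-dioxolan-4-yl]but-2-en-1-yl}-3,3-dimethylcyclohexan-1-one, via lithium enolate 17 (not isolated)
Conditions: MeLi, THF, 0 °C to rt; then 16, DMPU, −78 to −20 °C
Reagents that add atoms: none
Why: Regiospecific enolate alkylation, in which MeLi cleaves only the enol silane and the lithium enolate is alkylated at CH2Br (SN2) on the face anti to the pseudoaxial methyl of the adjacent quaternary carbon in the half-chair that keeps the silyloxy group pseudoequatorial, should set the new ring stereocentre trans to the silyl ether.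

Step 12
Reactants: 18 (2S,4R)-4-[(tert-butyldimethylsilyl)oxy]-2-{(2Z)-3-[(4R)-2,2-dimethyl-1,3-dioxolan-4-yl]but-2-en-1-yl}-3,3-dimethylcyclohexan-1-one
Product: 19 tert-butyl{[(1R,3R)-3-{(2Z)-3-[(4R)-2,2-dimethyl-1,3-dioxolan-4-yl]but-2-en-1-yl}-2,2-dimethyl-4-methylidenecyclohexyl]oxy}dimethylsilane
Conditions: Zn, CH2Br2, TiCl4, THF/CH2Cl2, 0 °C to rt
Reagents that add atoms: dibromomethane, BrCBr
Why: Takai–Lombardo methylenation is non-basic and should convert the hindered, epimerisable ketone into the exocyclic methylene without touching the α-stereocentre, the silyl ether or the acetonide.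

Step 13
Reactants: 19 tert-butyl{[(1R,3R)-3-{(2Z)-3-[(4R)-2,2-dimethyl-1,3-dioxolan-4-yl]but-2-en-1-yl}-2,2-dimethyl-4-methylidenecyclohexyl]oxy}dimethylsilane
Product: 20 (1R,3R)-3-{(2Z)-3-[(4R)-2,2-dimethyl-1,3-dioxolan-4-yl]but-2-en-1-yl}-2,2-dimethyl-4-methylidenecyclohexan-1-ol
Conditions: Bu4NF, THF, 50 °C
Reagents that add atoms: none
Why: Fluoride desilylation of the secondary silyl ether frees the alcohol, which lies trans to the side chain and is therefore axial in the chair with the equatorial side chain, the arrangement needed for backside displacement.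

Step 14
Reactants: 20 (1R,3R)-3-{(2Z)-3-[(4R)-2,2-dimethyl-1,3-dioxolan-4-yl]but-2-en-1-yl}-2,2-dimethyl-4-methylidenecyclohexan-1-ol
Product: 21 (4R)-4-{(2Z)-4-[(1R,3S)-3-bromo-2,2-dimethyl-6-methylidenecyclohexyl]but-2-en-2-yl}-2,2-dimethyl-1,3-dioxolane
Conditions: CBr4, PPh3, pyridine, toluene, 60 °C
Reagents that add atoms: carbon tetrabromide, BrC(Br)(Br)Br
Why: Appel reaction, in which bromide displaces the alkoxyphosphonium group in an SN2 step with inversion, should turn the (R)-carbinol into the (S)-bromide cis to the side chain, in line with Appel brominations of axial neopentylic alcohols in 2,2-dimethylcyclohexane terpenoid rings, while pyridine buffers the medium for the acetonide and the exocyclic alkene.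

Step 15
Reactants: 21 (4R)-4-{(2Z)-4-[(1R,3S)-3-bromo-2,2-dimethyl-6-methylidenecyclohexyl]but-2-en-2-yl}-2,2-dimethyl-1,3-dioxolane
Product: 22 (2R,3Z)-5-[(1R,3S)-3-bromo-2,2-dimethyl-6-methylidenecyclohexyl]-3-methylpent-3-ene-1,2-diol
Conditions: AcOH/H2O (4:1), 40 °C
Reagents that add atoms: none
Why: Mild acid-catalysed hydrolysis of the isopropylidene acetal (acetonide cleavage) frees the 1,2-diol while the secondary bromide, the exocyclic methylene and the allylic stereocentre should be stable.

Step 16
Reactants: 22 (2R,3Z)-5-[(1R,3S)-3-bromo-2,2-dimethyl-6-methylidenecyclohexyl]-3-methylpent-3-ene-1,2-diol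
Product: 23 (2R,3Z)-1-bromo-5-[(1R,3S)-3-bromo-2,2-dimethyl-6-methylidenecyclohexyl]-3-methylpent-3-en-2-ol
Conditions: CBr4, PPh3, pyridine, CH2Cl2, −20 to 0 °C
Reagents that add atoms: carbon tetrabromide, BrC(Br)(Br)Br
Why: Appel reaction with one equivalent of reagent at low temperature should be selective for the primary hydroxyl of the 1,2-diol over the more hindered allylic secondary one, which installs the CH2Br group without touching the carbinol stereocentre.

Step 17
Reactants: 23 (2R,3Z)-1-bromo-5-[(1R,3S)-3-bromo-2,2-dimethyl-6-methylidenecyclohexyl]-3-methylpent-3-en-2-ol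
Product: 24 (2R,3Z)-1-bromo-5-[(1R,3S)-3-bromo-2,2-dimethyl-6-methylidenecyclohexyl]-3-methylpent-3-en-2-yl acetate
Conditions: Ac2O, pyridine, DMAP (cat.), CH2Cl2, 0 °C
Reagents that add atoms: acetic anhydride, CC(=O)OC(C)=O
Why: DMAP-catalysed acylation of the remaining secondary alcohol with acetic anhydride should give the acetate with retention, the weakly basic medium avoiding epoxide formation from the bromohydrin.

## Compound list

1 | mesityl oxide (4-methylpent-3-en-2-one) | CC(=O)C=C(C)C | starting material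
2 | lithium 4-methylpenta-1,3-dien-2-olate | [Li]OC(=C)C=C(C)C | intermediate
3 | tert-butyldimethyl[(4-methylpenta-1,3-dien-2-yl)oxy]silane | C=C(O[Si](C)(C)C(C)(C)C)C=C(C)C | intermediate
4 | acrolein (prop-2-enal) | C=CC=O | starting material
5 | rac-4-[(tert-butyldimethylsilyl)oxy]-2,2-dimethylcyclohex-3-ene-1-carbaldehyde | O=CC1CCC(O[Si](C)(C)C(C)(C)C)=CC1(C)C | intermediate
6 | 4-[(tert-butyldimethylsilyl)oxy]-2,2-dimethylcyclohex-3-en-1-one | O=C1CCC(O[Si](C)(C)C(C)(C)C)=CC1(C)C | intermediate
7 | (1R)-4-[(tert-butyldimethylsilyl)oxy]-2,2-dimethylcyclohex-3-en-1-ol | O[C@@H]1CCC(O[Si](C)(C)C(C)(C)C)=CC1(C)C | intermediate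
8 | tert-butyl({(1R)-4-[(tert-butyldimethylsilyl)oxy]-2,2-dimethylcyclohex-3-en-1-yl}oxy)dimethylsilane | CC(C)(C)[Si](C)(C)O[C@@H]1CCC(O[Si](C)(C)C(C)(C)C)=CC1(C)C | intermediate
9 | methyl (4S)-2,2-dimethyl-1,3-dioxolane-4-carboxylate | COC(=O)[C@H](CO1)OC1(C)C | starting material
10 | (4S)-N-methoxy-N,2,2-trimethyl-1,3-dioxolane-4-carboxamide | CON(C)C(=O)[C@H](CO1)OC1(C)C | intermediate
11 | 1-[(4S)-2,2-dimethyl-1,3-dioxolan-4-yl]ethan-1-one | CC(=O)[C@H](CO1)OC1(C)C | intermediate
12 | {2-[(tert-butyldimethylsilyl)oxy]ethyl}triphenylphosphonium bromide | CC(C)(C)[Si](C)(C)OCC[P+](c1ccccc1)(c1ccccc1)c1ccccc1.[Br-] | starting material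
13 | tert-butyldimethyl[2-(triphenyl-λ5-phosphanylidene)ethoxy]silane (ylide) | CC(C)(C)[Si](C)(C)OCC=P(c1ccccc1)(c1ccccc1)c1ccccc1 | intermediate
14 | tert-butyl({(2Z)-3-[(4R)-2,2-dimethyl-1,3-dioxolan-4-yl]but-2-en-1-yl}oxy)dimethylsilane | CC(C)(C)[Si](C)(C)OC/C=C(/C)[C@H](CO1)OC1(C)C | intermediate
15 | (2Z)-3-[(4R)-2,2-dimethyl-1,3-dioxolan-4-yl]but-2-en-1-ol | OC/C=C(/C)[C@H](CO1)OC1(C)C | intermediate
16 | (4R)-4-[(2Z)-4-bromobut-2-en-2-yl]-2,2-dimethyl-1,3-dioxolane | BrC/C=C(/C)[C@H](CO1)OC1(C)C | intermediate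
17 | lithium (4R)-4-[(tert-butyldimethylsilyl)oxy]-3,3-dimethylcyclohex-1-en-1-olate | [Li]OC1=CC(C)(C)[C@H](O[Si](C)(C)C(C)(C)C)CC1 | intermediate
18 | (2S,4R)-4-[(tert-butyldimethylsilyl)oxy]-2-{(2Z)-3-[(4R)-2,2-dimethyl-1,3-dioxolan-4-yl]but-2-en-1-yl}-3,3-dimethylcyclohexan-1-one | O=C1CC[C@@H](O[Si](C)(C)C(C)(C)C)C(C)(C)[C@@H]1C/C=C(/C)[C@H](CO2)OC2(C)C | intermediate
19 | tert-butyl{[(1R,3R)-3-{(2Z)-3-[(4R)-2,2-dimethyl-1,3-dioxolan-4-yl]but-2-en-1-yl}-2,2-dimethyl-4-methylidenecyclohexyl]oxy}dimethylsilane | C=C1CC[C@@H](O[Si](C)(C)C(C)(C)C)C(C)(C)[C@@H]1C/C=C(/C)[C@H](CO2)OC2(C)C | intermediate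
20 | (1R,3R)-3-{(2Z)-3-[(4R)-2,2-dimethyl-1,3-dioxolan-4-yl]but-2-en-1-yl}-2,2-dimethyl-4-methylidenecyclohexan-1-ol | C=C1CC[C@@H](O)C(C)(C)[C@@H]1C/C=C(/C)[C@H](CO2)OC2(C)C | intermediate
21 | (4R)-4-{(2Z)-4-[(1R,3S)-3-bromo-2,2-dimethyl-6-methylidenecyclohexyl]but-2-en-2-yl}-2,2-dimethyl-1,3-dioxolane | C=C1CC[C@H](Br)C(C)(C)[C@@H]1C/C=C(/C)[C@H](CO2)OC2(C)C | intermediate
22 | (2R,3Z)-5-[(1R,3S)-3-bromo-2,2-dimethyl-6-methylidenecyclohexyl]-3-methylpent-3-ene-1,2-diol | C=C1CC[C@H](Br)C(C)(C)[C@@H]1C/C=C(/C)[C@H](CO)O | intermediate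
23 | (2R,3Z)-1-bromo-5-[(1R,3S)-3-bromo-2,2-dimethyl-6-methylidenecyclohexyl]-3-methylpent-3-en-2-ol | C=C1CC[C@H](Br)C(C)(C)[C@@H]1C/C=C(/C)[C@H](CBr)O | intermediate
24 | (2R,3Z)-1-bromo-5-[(1R,3S)-3-bromo-2,2-dimethyl-6-methylidenecyclohexyl]-3-methylpent-3-en-2-yl acetate | C=C1CC[C@H](Br)C(C)(C)[C@@H]1C/C=C(/C)[C@H](CBr)OC(C)=O | target

## Step count and risks

Total step count: 17. Longest linear sequence: 12 steps (steps 1–5 then 11–17; the side-chain arm, steps 6–10 then 11–17, is equally long).

Steps most likely to fail: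

1. Step 14. The SN2 displacement at the neopentylic ring carbon is slow, so E2 elimination towards the ring CH2 and ionisation with Wagner–Meerwein methyl migration (ring contraction) may take over. The fallback sets out from 20 and returns at 21. Oxidation of 20 with Dess–Martin periodinane (CH2Cl2) should give the ring ketone F1. NaBH4 (MeOH, 0 °C) should reduce it by axial hydride attack to the equatorial cis-alcohol F2. Sulfonylation with quinoline-8-sulfonyl chloride (DMAP, CH2Cl2) gives the chelating quinoline-8-sulfonate F3. TiBr4 (CH2Cl2, −78 °C) then binds this leaving group and hands bromide over from the same face, a front-side substitution with retention, which should lead to 21 without a backside approach.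

2. Step 11. C-alkylation next to the quaternary carbon with a trisubstituted allylic bromide is slow, so proton transfer between product and enolate (loss of regiocontrol, alkylation at the ring CH2) and O-alkylation may compete. The fallback sets out from 8 and returns at 19. Enolate 17 is generated as before and alkylated with tert-butyl bromoacetate, a small and far more reactive electrophile, to give the keto ester F4. Zn/CH2Br2/TiCl4 gives the methylidene ester F5, iBu2AlH the primary alcohol F6, I2/PPh3/imidazole the iodide F7, and PPh3 (MeCN, 80 °C) the phosphonium iodide F8. KN(SiMe3)2 forms the ylide F9, whose Z-selective Wittig reaction with ketone 11 gives 19.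

3. Step 2. The silyl group may be lost from the open-chain Mukaiyama–Michael intermediate before ring closure, and acrolein may polymerise under the Lewis acid. The fallback sets out from 2 and returns at 6, replacing steps 1–3. Lithium dienolate 2 is combined with phenyl vinyl sulfone (THF, −78 to 0 °C). Michael addition followed by ring-closing Michael addition of the sulfonyl carbanion to the β,β-dimethyl enone (anionic double Michael reaction) should give the cyclic lithium enolate F10. This is silylated in the same flask (TBSCl, DMPU) to the sulfonyl enol silane F11. n-BuLi (THF, −78 °C) gives the α-lithio sulfone F12, and Me3SiOOSiMe3 (oxidative desulfonylation) gives ketone 6.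

## Further compounds

F1 | step 14 | (3R)-3-{(2Z)-3-[(4R)-2,2-dimethyl-1,3-dioxolan-4-yl]but-2-en-1-yl}-2,2-dimethyl-4-methylidenecyclohexan-1-one | C=C1CCC(=O)C(C)(C)[C@@H]1C/C=C(/C)[C@H](CO2)OC2(C)C
F2 | step 14 | (1S,3R)-3-{(2Z)-3-[(4R)-2,2-dimethyl-1,3-dioxolan-4-yl]but-2-en-1-yl}-2,2-dimethyl-4-methylidenecyclohexan-1-ol | C=C1CC[C@H](O)C(C)(C)[C@@H]1C/C=C(/C)[C@H](CO2)OC2(C)C
F3 | step 14 | (1S,3R)-3-{(2Z)-3-[(4R)-2,2-dimethyl-1,3-dioxolan-4-yl]but-2-en-1-yl}-2,2-dimethyl-4-methylidenecyclohexyl quinoline-8-sulfonate | C=C1CC[C@H](OS(=O)(=O)c3cccc4cccnc34)C(C)(C)[C@@H]1C/C=C(/C)[C@H](CO2)OC2(C)C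
F4 | step 11 | tert-butyl 2-[(1S,3R)-3-[(tert-butyldimethylsilyl)oxy]-2,2-dimethyl-6-oxocyclohexyl]acetate | O=C1CC[C@@H](O[Si](C)(C)C(C)(C)C)C(C)(C)[C@@H]1CC(=O)OC(C)(C)C
F5 | step 11 | tert-butyl 2-[(1R,3R)-3-[(tert-butyldimethylsilyl)oxy]-2,2-dimethyl-6-methylidenecyclohexyl]acetate | C=C1CC[C@@H](O[Si](C)(C)C(C)(C)C)C(C)(C)[C@@H]1CC(=O)OC(C)(C)C
F6 | step 11 | 2-[(1R,3R)-3-[(tert-butyldimethylsilyl)oxy]-2,2-dimethyl-6-methylidenecyclohexyl]ethan-1-ol | C=C1CC[C@@H](O[Si](C)(C)C(C)(C)C)C(C)(C)[C@@H]1CCO
F7 | step 11 | tert-butyl{[(1R,3R)-3-(2-iodoethyl)-2,2-dimethyl-4-methylidenecyclohexyl]oxy}dimethylsilane | C=C1CC[C@@H](O[Si](C)(C)C(C)(C)C)C(C)(C)[C@@H]1CCI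
F8 | step 11 | {2-[(1R,3R)-3-[(tert-butyldimethylsilyl)oxy]-2,2-dimethyl-6-methylidenecyclohexyl]ethyl}triphenylphosphonium iodide | C=C1CC[C@@H](O[Si](C)(C)C(C)(C)C)C(C)(C)[C@@H]1CC[P+](c2ccccc2)(c2ccccc2)c2ccccc2.[I-]
F9 | step 11 | tert-butyldimethyl({(1R,3R)-2,2-dimethyl-4-methylidene-3-[2-(triphenyl-λ5-phosphanylidene)ethyl]cyclohexyl}oxy)silane (ylide) | C=C1CC[C@@H](O[Si](C)(C)C(C)(C)C)C(C)(C)[C@@H]1CC=P(c2ccccc2)(c2ccccc2)c2ccccc2
F10 | step 2 | lithium 3,3-dimethyl-4-(phenylsulfonyl)cyclohex-1-en-1-olate (racemic) | [Li]OC1=CC(C)(C)C(S(=O)(=O)c2ccccc2)CC1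
F11 | step 2 | tert-butyl{[3,3-dimethyl-4-(phenylsulfonyl)cyclohex-1-en-1-yl]oxy}dimethylsilane (racemic) | CC(C)(C)[Si](C)(C)OC1=CC(C)(C)C(S(=O)(=O)c2ccccc2)CC1
F12 | step 2 | tert-butyl{[4-lithio-3,3-dimethyl-4-(phenylsulfonyl)cyclohex-1-en-1-yl]oxy}dimethylsilane (racemic) | CC(C)(C)[Si](C)(C)OC1=CC(C)(C)C([Li])(S(=O)(=O)c2ccccc2)CC1
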